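In this flask the product cannot exceed what the partner makes once the protic impurity has titrated part of it away.

| flask | solid substrate | partner | protic impurity | remark | time |
|---|---|---|---|---|---|
| ochre | 0.024 M | 1.1 equiv (in portions, 2) | 3.2 mM | run made earlier; portions every 3.0 min |  |
| grey | 0.024 M | 1.1 equiv (in portions, 2) | 7.2 mM | run made earlier; portions every 3.0 min |  |
| red | 0.024 M | 2.2 equiv (in portions, 2) | 4.8 mM | run made earlier; portions every 3.0 min |  |
| flask | 0.024 M | 1.10 equiv (in portions, 2) | 4.80 mM | the portions of partner follow each other after 3.0 min, the first at the start | 3.0 d |

| run | time / d | solid substrate / % | product / % | starting material / % |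
|---|---|---|---|---|
| ochre | 0.250 | 50.6 | 42.8 | 5.8 |
| ochre | 0.833 | 0 | 96.5 | 3.3 |
| ochre | 1.25 | 0 | 95.6 | 3.9 |
| ochre | 2.00 | 0 | 96.1 | 3.0 |
| ochre | 3.00 | 0.4 | 96.6 | 3.0 |
| grey | 0.250 | 51.8 | 41.0 | 7.2 |
| grey | 0.417 | 26.0 | 64.6 | 8.7 |
| grey | 0.833 | 2.9 | 80.3 | 16.8 |
| grey | 1.67 | 2.3 | 80.1 | 17.6 |
| grey | 3.00 | 3.0 | 79.8 | 17.1 |
| red | 0.250 | 44.1 | 49.6 | 4.7 |
| red | 0.833 | 0 | 99.8 | 0.5 |
| red | 1.25 | 0 | 100.3 | 0.7 |
| red | 2.00 | 0 | 99.5 | 0.5 |
| red | 3.00 | 0.2 | 99.6 | 0 |

(standard deviation of a reading: 0.5 percentage points)

- solid substrate is a solid; its amount is given per volume of the solution
- at the start none of the solid substrate is in solution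
- what has only dissolved of solid substrate counts as not reacted
- the reaction counts as stopped when no species that holds the solid substrate changes by six tenths of a point or more over the second half of the time
- starting material means what is dissolved; the solid is not counted in it

- why nothing more happens at 3.0 d, or that something still does (for what has run out or reacted, a solid counts together with what of it has only dissolved) (the partner has run out first / all of the solid substrate has reacted / it is still moving)
- part of the solid substrate that has turned into other species by 3.0 d (what has only dissolved does not count)
- amount of product at 3.0 d, in percent of the solid substrate charged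
- amount of starting material at 3.0 d, in percent of the solid substrate charged

For the flask, the equivalents of partner minus those of protic impurity, c(protic impurity) over c(solid substrate), come to 90.0%; I call this the usable partner. The earlier runs test it at 3.00 d: ochre has usable partner 96.7% and product 96.6%, grey 80.0% and 79.8%, while red, with 200%, reads 99.6%. Grey reads starting material 17.1% beside solid substrate 3.0%, which I take as the saturation reading. In the flask the usable partner is less than the charge of solid substrate, so the partner is the limiting reagent, and the remainder, 10.0%, is less than that reading, so I expect it dissolved. Ochre and grey stand flat by 0.833 d, so I expect a stop before 3.0 d.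

The forecast says the partner has run out first, with conversion 90%, product 90% and starting material 10%: “The remaining 10% is below solubility, so it all dissolves.” My reckoning gives the same.

The flask gives the partner has run out first, with conversion 90.0%, product 90.0% and starting material 10.0%.

    starting material + partner → product, rate k1*[starting material]*[partner]^0.5 (k = 0.160 /M^0.5/min)
    solid substrate ⇌ starting material, rate k2*(cs2 - [starting material]) while solid is left; crystals form when [starting material] > cs2 (solubility = 4.10 mM, k = 0.0120 /min)
    partner + protic impurity → quenched reagent (k = 18.0 /M/min)

The usable partner 90.0% carries no clock, whereas the flask takes 0.267 d to reach half of its conversion, and the crawl of solid substrate into solution makes no difference to the conversion at 3.0 d. A neighbouring flask, the same but with c(protic impurity) 0.0082 M, has usable partner 75.8%, and its remainder 24.2% is more than the grey reading. It gives product 75.8%, starting material 17.1% and, at 3.00 d, solid substrate 7.08%.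

(The earlier runs and the new flask come from a simulation for an exercise; noise was put on by code.)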